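If Spx2 is what I have little of, what I want to know is how much of it ends as links.

    Spx + Spx2 ⇌ Tgt + Byp (K1 = 190, k1 = 171 M⁻¹ s⁻¹)
    Spx2 + Spx3 → Sdp (k2 = 16.7 M⁻¹ s⁻¹)
    Spx2 → Sdp2 (k3 = 0.127 s⁻¹)

Spx 5.0 mM; Spx2 0.980 equiv; Spx3 5.00 mM; time 8.0 s

- whether the average number of monomer units in a chain (unreacted monomers counted as chains of one) reaches 10 by 8.0 s (no / yes)
- average number of monomer units in a chain (unreacted monomers counted as chains of one) at 8.0 s

- each molecule carries two end groups: a chain counts once for every two ends that are left, dead ends included; the units are half of the end groups of the two monomers charged
- run time (flask): 8.0 s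

I began with the end groups. The flask held 4.90 mM of Spx2 against 5.0 mM of Spx, so Spx2 was the limiting reagent. There were 4.95 mM of units, each link removes one chain, and so the length is units over units minus links; the length asked for needed 4.46 mM of links.

Next I counted turnovers per Spx2. At the start, linking ran at 0.855 s⁻¹. The side steps, taking [Spx3] as constant (pseudo-first-order), ran at 0.211 s⁻¹. That share, 80.2%, gave 3.93 mM of links.

The weak link was holding that share constant, since linking slows as [Spx] falls. So I took the break-even level, the [Spx] at which a Spx2 is as likely to be lost as to link, side rate over linking constant: 1.23 mM. With [Spx3] held constant and the way back left out, while [Spx] falls from its charge to a lower value, the side steps take this level times the logarithm of the ratio of the two. Using my first figure, that left 3.00 mM of links, less than that figure, so I tried a value between the two. The midpoint, 3.47 mM, returned 3.45 mM, fewer links than the length asked for needed, so I committed to a length of 3.29. Even at the [Spx] those links left, Spx2 had 3.81 turnovers in 8.0 s, so I reckoned 2.21% of its charge unused and neglected that. I left out the way back.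

The forecast answered no and gave 3.15, with “the reverse step barely mattering”, a little lower than my figure.

The flask gave no and 3.20. At 8.00 s, [Spx] stood at 31.9% of its charge. The break-even level turns that reading into 1.41 mM of side loss, and Sdp and Sdp2 together held 1.42 mM. In the neighbouring flask with 0.590 equiv of Spx2, the level is unchanged and [Spx] read 55.7% of its charge, so the side loss comes to 0.719 mM. That leaves 2.23 mM of links, and its Tgt stood at 2.21 mM.

(Its constants come from no measurement; the rest is arithmetic.)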